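**Assumption:** the target SMILES has no stereocentres or stereo-descriptors, so the compound is achiral and is made as drawn.

**Retrosynthetic overview**
1. Target 6 ⇒ benzylic C–S disconnection: methanesulfinate plus hydroxy-para-quinone methide 4 (1,6-addition with re-aromatisation).
2. 4 ⇒ ortho-quinone 3 by tautomerisation (possible because one OH of the target is para to the benzylic carbon); 3 ⇒ catechol 2 by oxidation.
3. 2 ⇒ 4-methylcatechol 1 by exhaustive ring bromination (three C–Br bonds).
4. No ring is formed: the benzene ring is bought in 1. No protecting groups are used.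

**Route**

Step 1
Reactants: 1 4-methylbenzene-1,2-diol (4-methylcatechol)
Product: 2 3,4,6-tribromo-5-methylbenzene-1,2-diol
Conditions: Br2 (3.1 equiv), AcOH, 10 °C to rt, 3 h, dark; aq NaHSO3 quench
Reagents that add atoms: bromine, BrBr
Why: Electrophilic aromatic bromination of a strongly activated catechol, whose three free ring positions are each ortho or para to a hydroxyl and are all filled by three equivalents of Br2 (as catechol itself goes to tetrabromocatechol), while low temperature and darkness hold back side-chain bromination; no stereocentre is formed.

Step 2
Reactants: 2 3,4,6-tribromo-5-methylbenzene-1,2-diol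
Product: 3 3,4,6-tribromo-5-methylcyclohexa-3,5-diene-1,2-dione
Conditions: NaIO4 on wet SiO2 (1.3 equiv), CH2Cl2, 0 °C, 20 min, dark; filter through Na2SO4, evaporate below 20 °C, use the same day
Reagents that add atoms: none
Why: Two-electron periodate oxidation of a catechol to its ortho-quinone through the cyclic periodate ester, run on a slightly acidic surface without base or nucleophile so that the halogenated quinone (an isolable red solid like other tetrasubstituted halo-ortho-quinones) does not tautomerise; no stereocentre is formed.

Step 3
Reactants: 3 3,4,6-tribromo-5-methylcyclohexa-3,5-diene-1,2-dione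
Product: 6 3,4,6-tribromo-5-[(methanesulfonyl)methyl]benzene-1,2-diol, via para-quinone methide 4 (not isolated), via benzylic acetate 5 (not isolated)
Conditions: 3 in CH2Cl2 added over 1 h to NaOAc (2 equiv) in DMF/AcOH 4:1, 0 °C, N2, dark, until the red colour is gone; then CH3SO2Na (1.5 equiv), rt to 40 °C, 2 h; aq Na2S2O4 wash
Reagents that add atoms: sodium methanesulfinate CH3SO2Na, CS(=O)[O-].[Na+]; acetic acid, CC(=O)O (incorporated only in intermediate 5)
Why: Proposed new method: a tautomerisation-relay benzylic C(sp3)–H sulfonylation of a methyl-ortho-quinone — the acetate/acetic acid couple shuttles one hydrogen of the C5 methyl group (gamma to the C1 carbonyl through C5=C6 and acidified by three bromines and two carbonyls) onto the C1 oxygen, converting 3 into the hydroxy-para-quinone methide 4; acetic acid parks 4 reversibly as the para-hydroxybenzylic acetate 5, and once no quinone is left the soft sulfur of methanesulfinate captures 4 (re-formed from 5 by loss of acetate) in an irreversible 1,6-addition that re-aromatises the ring and forms the benzylic C–S bond, every ring carbon being substituted so that ordinary quinone Michael addition cannot compete and the sulfinate never meeting 3 so that bromide displacement on the quinone is avoided; the closest known reaction types are the ortho-quinone to quinone methide tautomerisation of 4-alkylcatechol quinones, the pseudobromide chemistry of polybrominated para-cresols and the 1,6-addition of sulfinates to aryl-substituted para-quinone methides, none of which has been used to sulfonylate the methyl group of a methyl-ortho-quinone; no stereocentre is formed.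

**Compound list**
1 | 4-methylbenzene-1,2-diol (4-methylcatechol) | Cc1ccc(O)c(O)c1 | starting material
2 | 3,4,6-tribromo-5-methylbenzene-1,2-diol | Cc1c(Br)c(O)c(O)c(Br)c1Br | intermediate
3 | 3,4,6-tribromo-5-methylcyclohexa-3,5-diene-1,2-dione | CC1=C(Br)C(=O)C(=O)C(Br)=C1Br | intermediate
4 | 2,3,5-tribromo-6-hydroxy-4-methylidenecyclohexa-2,5-dien-1-one | C=C1C(Br)=C(O)C(=O)C(Br)=C1Br | intermediate
5 | (2,3,6-tribromo-4,5-dihydroxyphenyl)methyl acetate | CC(=O)OCc1c(Br)c(O)c(O)c(Br)c1Br | intermediate
6 | 3,4,6-tribromo-5-[(methanesulfonyl)methyl]benzene-1,2-diol | CS(=O)(=O)Cc1c(Br)c(O)c(O)c(Br)c1Br | target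

**Step count and risks**

Total step count: 3. Longest linear sequence: 3 steps (1 → 2 → 3 → 6).

Steps most likely to fail, most risky first:

**Step 3 (proposed new method).** The risks are:
- slow tautomerisation of 3;
- redox exchange between 3 and catechol-level 5, which returns 2 (recyclable through step 2) and gives over-oxidised material;
- oligomerisation of 4;
- displacement of a ring bromide by sulfinate if any 3 survives into the second stage.

Fallback with known chemistry only, setting out from compound 2 and coming back at compound 6. Acetylation of 2 (Ac2O, pyridine, DMAP cat., CH2Cl2, rt) gives 3,4,6-tribromo-5-methyl-1,2-phenylene diacetate F1. Wohl–Ziegler bromination (NBS 1.1 equiv, AIBN cat., PhCF3, 85 °C) gives 3,4,6-tribromo-5-(bromomethyl)-1,2-phenylene diacetate F2; the ring is fully substituted, so only the methyl group can react. S-Alkylation of CH3SO2Na (1.5 equiv, DMF, 50 °C) gives 3,4,6-tribromo-5-[(methanesulfonyl)methyl]-1,2-phenylene diacetate F3. Acid methanolysis (HCl from AcCl cat. in MeOH, 50 °C, N2) removes both acetates and delivers 6.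

**Step 2.** The electron-poor catechol may oxidise incompletely, or quinone 3 may tautomerise or dimerise on concentration and not be isolable.

Fallback that needs no quinone, setting out from compound 2 and coming back at compound 6. Side-chain bromination in the manner of the classical pseudobromide formation of polybrominated para-cresols (Br2 2–3 equiv, AcOH, 70 °C; ipso-bromination para to OH, loss of HBr to 4, re-addition of HBr) gives 3,4,6-tribromo-5-(bromomethyl)benzene-1,2-diol F4. This is treated directly with CH3SO2Na (2.2 equiv, DMF, 0 °C to rt); it loses HBr to 4 in the flask and takes up the sulfinate to give 6.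

**Step 1.** The third bromination (between OH and CH3) may stall, or excess Br2 may oxidise the free catechol or attack the methyl group.

Fallback on a protected ring, setting out from compound 1 and coming back at compound 2. Methylation (MeI, K2CO3, acetone, reflux) gives 1,2-dimethoxy-4-methylbenzene F5. Forced ionic bromination (Br2 3.3 equiv, iron powder cat., CHCl3, 0 °C to reflux, dark) gives 1,2,4-tribromo-5,6-dimethoxy-3-methylbenzene F6. Demethylation (BBr3 3 equiv, CH2Cl2, −78 °C to rt) gives 2.

**Further compounds**
F1 | step 3 | 3,4,6-tribromo-5-methyl-1,2-phenylene diacetate | CC(=O)Oc1c(Br)c(C)c(Br)c(Br)c1OC(C)=O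
F2 | step 3 | 3,4,6-tribromo-5-(bromomethyl)-1,2-phenylene diacetate | CC(=O)Oc1c(Br)c(CBr)c(Br)c(Br)c1OC(C)=O
F3 | step 3 | 3,4,6-tribromo-5-[(methanesulfonyl)methyl]-1,2-phenylene diacetate | CC(=O)Oc1c(Br)c(CS(C)(=O)=O)c(Br)c(Br)c1OC(C)=O
F4 | step 2 | 3,4,6-tribromo-5-(bromomethyl)benzene-1,2-diol | BrCc1c(Br)c(O)c(O)c(Br)c1Br
F5 | step 1 | 1,2-dimethoxy-4-methylbenzene | COc1ccc(C)cc1OC
F6 | step 1 | 1,2,4-tribromo-5,6-dimethoxy-3-methylbenzene | COc1c(Br)c(C)c(Br)c(Br)c1OC
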